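**Plan**

1. Retrosynthetic cuts: the C15 ester; the side-chain end (C13–C16 and C14–C15, alkyne carboalumination); C8–C17; ring A at C1–C10; ring B at C8–C9; C4–C5; the C9–C10 bond of an acyclic allylic alcohol.
2. Forward: two alkynes give a C9 carbinol with an E C10=C5 alkene; an Ireland–Claisen rearrangement joins the C4 arm; a carbonyl-ene reaction closes ring B and unveils C10=CH2; ring A is then closed at C1–C10; C17, the C13–C15 terminus and the C30 acyl chain follow.
3. Enabling feature: C10 is the quaternary fusion carbon of rings A and B, and its fourth substituent is the angular methyl C20. Drawn as an exocyclic methylene on ring B it is a latent tertiary radical; a vinyl ketone on the gem-dimethyl arm (temporary C3 carbonyl in ring A) offers C1 as acceptor.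
4. Stereochemistry: one catalytic asymmetric alkenylzinc addition sets a temporary C9 carbinol; the Claisen chair relays it to C5; the ene chair sets C9 (and a temporary C8 carbinol) from C5; the radical ring closure sets C10 from ring B; the 13E alkene comes from syn carbometalation.
5. Helpers and their removal: C3 ketone (tosylhydrazone reduction); C8 carbinol (oxidised, then the enol triflate that receives C17); silyl groups (fluoride, last step).

Key step: step 8

Assumption: 30-hydroxytriacontanoic acid (26) is taken as a purchasable lipid standard; locants C1–C20 follow labdane numbering.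

**Route**

Step 1
Reactants: 1 5-(trimethylsilyl)pent-4-yn-1-ol
Product: 2 5-(trimethylsilyl)pent-4-ynal
Conditions: Dess–Martin periodinane, NaHCO3, CH2Cl2, 0 °C to rt
Reagents that add atoms: none
Why: Dess–Martin oxidation of a primary alcohol stops at the aldehyde and leaves the silylalkyne untouched.

Step 2
Reactants: 3 1-propynyllithium; 4 3-bromo-1,1-dimethoxypropane
Product: 5 6,6-dimethoxyhex-2-yne
Conditions: THF/DMPU, −20 °C to rt
Reagents that add atoms: none
Why: SN2 alkylation of a lithium acetylide by a primary bromide in a dipolar co-solvent, with the acetal inert to the acetylide.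

Step 3
Reactants: 5 6,6-dimethoxyhex-2-yne; 2 5-(trimethylsilyl)pent-4-ynal
Product: 8 (5R,6E)-10,10-dimethoxy-6-methyl-1-(trimethylsilyl)dec-6-en-1-yn-5-ol, via alkenylzirconocene chloride 6 (not isolated), via alkenylmethylzinc 7 (not isolated)
Conditions: Cp2Zr(H)Cl, CH2Cl2, rt; Me2Zn, toluene, −65 °C; (−)-3-exo-morpholinoisoborneol (10 mol %), then 2, −30 to 0 °C; aq NH4Cl
Reagents that add atoms: none
Why: syn-hydrozirconation puts zirconium on the less hindered, methyl-bearing alkyne carbon, zinc transmetalation keeps the E geometry, and ligand-accelerated alkenylzinc addition to the Si face of the aldehyde should give the R carbinol (hydrozirconation, zirconium-to-zinc transmetalation, catalytic asymmetric alkenylation).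

Step 4
Reactants: 8 (5R,6E)-10,10-dimethoxy-6-methyl-1-(trimethylsilyl)dec-6-en-1-yn-5-ol
Product: 9 (5R,6E)-10,10-dimethoxy-6-methyl-1-(trimethylsilyl)dec-6-en-1-yn-5-yl 2-methylpropanoate
Conditions: isobutyryl chloride, pyridine, DMAP (cat.), CH2Cl2, 0 °C to rt
Reagents that add atoms: isobutyryl chloride CC(C)C(Cl)=O
Why: routine acylation of a secondary allylic alcohol, which brings in C3, C4 and both C4 methyls.

Step 5
Reactants: 9 (5R,6E)-10,10-dimethoxy-6-methyl-1-(trimethylsilyl)dec-6-en-1-yn-5-yl 2-methylpropanoate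
Product: 12 (3S,4E)-3-(3,3-dimethoxypropyl)-2,2,4-trimethyl-9-(trimethylsilyl)non-4-en-8-ynoic acid, via silyl ketene acetal 10 (not isolated), via trimethylsilyl ester 11 (not isolated)
Conditions: LiN(iPr)2, Me3SiCl, THF, −78 °C, then 60 °C; aq citric acid (pH 4), 0 °C
Reagents that add atoms: none
Why: Ireland–Claisen rearrangement through a chair with C11 equatorial forms C4–C5 suprafacially, so the R carbinol at C9 is relayed to C5 and the new C9=C10 alkene is E; the symmetric isobutyrate enolate has no geometry issue.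

Step 6
Reactants: 12 (3S,4E)-3-(3,3-dimethoxypropyl)-2,2,4-trimethyl-9-(trimethylsilyl)non-4-en-8-ynoic acid
Product: 14 (4S,5E)-5-methyl-4-(2-methyl-3-oxopent-4-en-2-yl)-10-(trimethylsilyl)dec-5-en-9-ynal, via vinyl ketone acetal 13 (not isolated)
Conditions: CH2=CHLi (3 equiv, from Sn(CH=CH2)4 and MeLi), THF, −78 to 0 °C; inverse quench into 2 M HCl/THF, rt
Reagents that add atoms: vinyllithium [Li]C=C; water O
Why: vinyllithium adds to the lithium carboxylate to give a dilithio gem-diolate that cannot over-add, and the acidic quench releases the vinyl ketone and hydrolyses the dimethyl acetal to the aldehyde (organolithium–carboxylate ketone synthesis, acetal hydrolysis).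

Step 7
Reactants: 14 (4S,5E)-5-methyl-4-(2-methyl-3-oxopent-4-en-2-yl)-10-(trimethylsilyl)dec-5-en-9-ynal
Product: 15 4-[(1S,3S,4R)-4-hydroxy-2-methylidene-3-[4-(trimethylsilyl)but-3-yn-1-yl]cyclohexyl]-4-methylpent-1-en-3-one
Conditions: Me2AlCl (1.5 equiv), CH2Cl2, −78 to −40 °C; 1 M HCl, 0 °C
Reagents that add atoms: none
Why: type-2 intramolecular carbonyl-ene reaction in which C9 of the trisubstituted alkene attacks the aldehyde while a C20 hydrogen moves to oxygen, closing ring B at C8–C9 and unveiling C10=CH2; a chair with the C5 arm and C11 equatorial (C11 from the E alkene) should give the 5,9-cis ring with an axial C8 hydroxyl.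

Step 8
Reactants: 15 4-[(1S,3S,4R)-4-hydroxy-2-methylidene-3-[4-(trimethylsilyl)but-3-yn-1-yl]cyclohexyl]-4-methylpent-1-en-3-one
Product: 16 (4aR,5S,6R,8aS)-6-hydroxy-1,1,4a-trimethyl-5-[4-(trimethylsilyl)but-3-yn-1-yl]octahydronaphthalen-2(1H)-one
Conditions: Fe(acac)3 (30 mol %), PhSiH3 (2.5 equiv), EtOH/ethylene glycol 5:1, 0.01 M, 60 °C
Reagents that add atoms: none
Why: An iron hydride formed from Fe(acac)3 and PhSiH3 transfers a hydrogen atom to the CH2 end of the exocyclic alkene, which turns C20 into the angular methyl and C10 into a tertiary radical; this nucleophilic radical adds to C1 of the tethered vinyl ketone, and the α-keto radical is reduced by divalent iron to the enolate and protonated by ethanol. The closest known reaction type is the iron-mediated reductive olefin coupling (hydrogen-atom-transfer-initiated Giese addition) in its intramolecular form. Ring A closes 6-endo-trig, the favoured mode for a radical two atoms away from the enone carbonyl, because 5-exo attack at the α-carbon is polarity-mismatched. C10 is controlled by ring B: the cis C5 and C9 substituents hold the chair with both equatorial, and the C4 arm then bonds to C10 along the equatorial direction through a chair-like ring A, as in the second ring closure of radical polyene cyclisations, which puts C20 axial and anti to H5 (trans-decalin). The step needs hydrogen-atom transfer to the electron-rich 1,1-disubstituted alkene in preference to the electron-poor enone and the silylalkyne, which the hydridic character of the iron hydride and high dilution should secure.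

Step 9
Reactants: 16 (4aR,5S,6R,8aS)-6-hydroxy-1,1,4a-trimethyl-5-[4-(trimethylsilyl)but-3-yn-1-yl]octahydronaphthalen-2(1H)-one
Product: 18 (1S,2R,4aR,8aR)-5,5,8a-trimethyl-1-[4-(trimethylsilyl)but-3-yn-1-yl]decahydronaphthalen-2-ol, via tosylhydrazone 17 (not isolated)
Conditions: TsNHNH2, TsOH (cat.), EtOH, 78 °C; then catecholborane, CHCl3, 0 °C; NaOAc·3H2O, 60 °C
Reagents that add atoms: none
Why: hydroboration of the C3 tosylhydrazone followed by loss of sulfinate and N2 removes the activating ketone under non-basic conditions that spare the silylalkyne and the free hydroxyl (tosylhydrazone reduction with catecholborane).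

Step 10
Reactants: 18 (1S,2R,4aR,8aR)-5,5,8a-trimethyl-1-[4-(trimethylsilyl)but-3-yn-1-yl]decahydronaphthalen-2-ol
Product: 19 (1S,4aR,8aR)-5,5,8a-trimethyl-1-[4-(trimethylsilyl)but-3-yn-1-yl]octahydronaphthalen-2(1H)-one
Conditions: Dess–Martin periodinane, NaHCO3, CH2Cl2, rt
Reagents that add atoms: none
Why: Dess–Martin oxidation of the temporary C8 carbinol gives the ketone needed for C17; C9 is now α to a carbonyl with its equatorial side chain as the thermodynamic epimer, so a trace of base would correct any C9 epimer carried from step 7.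

Step 11
Reactants: 19 (1S,4aR,8aR)-5,5,8a-trimethyl-1-[4-(trimethylsilyl)but-3-yn-1-yl]octahydronaphthalen-2(1H)-one
Product: 20 (1S,4aR,8aR)-5,5,8a-trimethyl-1-[4-(trimethylsilyl)but-3-yn-1-yl]-1,4,4a,5,6,7,8,8a-octahydronaphthalen-2-yl trifluoromethanesulfonate
Conditions: KN(SiMe3)2, THF, −78 °C; PhNTf2, −78 to 0 °C
Reagents that add atoms: N-phenylbis(trifluoromethanesulfonimide) O=S(=O)(N(c1ccccc1)S(=O)(=O)C(F)(F)F)C(F)(F)F
Why: kinetic deprotonation takes the C7 methylene rather than the hindered C9 methine, so O-triflation fixes the C7=C8 double bond (enol triflate formation).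

Step 12
Reactants: 20 (1S,4aR,8aR)-5,5,8a-trimethyl-1-[4-(trimethylsilyl)but-3-yn-1-yl]-1,4,4a,5,6,7,8,8a-octahydronaphthalen-2-yl trifluoromethanesulfonate
Product: 21 [(1S,4aR,8aR)-5,5,8a-trimethyl-1-[4-(trimethylsilyl)but-3-yn-1-yl]-1,4,4a,5,6,7,8,8a-octahydronaphthalen-2-yl]methanol
Conditions: Bu3SnCH2OH, Pd(PPh3)4 (5 mol %), LiCl, 1,4-dioxane, 100 °C
Reagents that add atoms: (tributylstannyl)methanol CCCC[Sn](CCCC)(CCCC)CO
Why: Stille coupling of the enol triflate with the hydroxymethyl stannane installs C17 at the alcohol oxidation level without moving the C7=C8 alkene.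

Step 13
Reactants: 21 [(1S,4aR,8aR)-5,5,8a-trimethyl-1-[4-(trimethylsilyl)but-3-yn-1-yl]-1,4,4a,5,6,7,8,8a-octahydronaphthalen-2-yl]methanol
Product: 22 tert-butyl(dimethyl){[(1S,4aR,8aR)-5,5,8a-trimethyl-1-[4-(trimethylsilyl)but-3-yn-1-yl]-1,4,4a,5,6,7,8,8a-octahydronaphthalen-2-yl]methoxy}silane
Conditions: tert-butyldimethylsilyl chloride, imidazole, DMF, rt
Reagents that add atoms: tert-butyldimethylsilyl chloride CC(C)(C)[Si](C)(C)Cl
Why: silylation of the primary allylic C17 hydroxyl keeps it distinct from the C15 hydroxyl that is made in step 15 and acylated in step 17.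

Step 14
Reactants: 22 tert-butyl(dimethyl){[(1S,4aR,8aR)-5,5,8a-trimethyl-1-[4-(trimethylsilyl)but-3-yn-1-yl]-1,4,4a,5,6,7,8,8a-octahydronaphthalen-2-yl]methoxy}silane
Product: 23 {[(1S,4aR,8aR)-1-(but-3-yn-1-yl)-5,5,8a-trimethyl-1,4,4a,5,6,7,8,8a-octahydronaphthalen-2-yl]methoxy}(tert-butyl)dimethylsilane
Conditions: K2CO3, MeOH, rt
Reagents that add atoms: none
Why: methanolysis of the alkynyl C–Si bond frees the terminal alkyne while the silyl ether is inert to carbonate.

Step 15
Reactants: 23 {[(1S,4aR,8aR)-1-(but-3-yn-1-yl)-5,5,8a-trimethyl-1,4,4a,5,6,7,8,8a-octahydronaphthalen-2-yl]methoxy}(tert-butyl)dimethylsilane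
Product: 25 (2E)-5-[(1S,4aR,8aR)-2-{[tert-butyl(dimethyl)silyl]oxymethyl}-5,5,8a-trimethyl-1,4,4a,5,6,7,8,8a-octahydronaphthalen-1-yl]-3-methylpent-2-en-1-ol, via alkenylalane 24 (not isolated)
Conditions: Me3Al, Cp2ZrCl2 (25 mol %), CH2Cl2, 0 °C to rt; n-BuLi, THF, −30 °C; (CH2O)n, rt; dilute HCl, 0 °C
Reagents that add atoms: trimethylaluminium C[Al](C)C; paraformaldehyde (as formaldehyde) C=O
Why: Negishi carboalumination adds methyl and aluminium syn across the terminal alkyne with methyl on the internal carbon, and the alkenyl aluminate is trapped by formaldehyde with retention, giving the E trisubstituted allylic alcohol.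

Step 16
Reactants: 26 30-hydroxytriacontanoic acid
Product: 28 30-[(tert-butyldimethylsilyl)oxy]triacontanoic acid, via bis-silyl derivative 27 (not isolated)
Conditions: tert-butyldimethylsilyl chloride, imidazole, THF/DMF, 50 °C; then K2CO3, MeOH/THF/H2O, rt; acidify to pH 4
Reagents that add atoms: tert-butyldimethylsilyl chloride CC(C)(C)[Si](C)(C)Cl
Why: exhaustive silylation followed by selective hydrolysis of the labile silyl ester leaves the ω-silyl ether acid, which cannot self-esterify in step 17.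

Step 17
Reactants: 25 (2E)-5-[(1S,4aR,8aR)-2-{[tert-butyl(dimethyl)silyl]oxymethyl}-5,5,8a-trimethyl-1,4,4a,5,6,7,8,8a-octahydronaphthalen-1-yl]-3-methylpent-2-en-1-ol; 28 30-[(tert-butyldimethylsilyl)oxy]triacontanoic acid
Product: 29 (2E)-5-[(1S,4aR,8aR)-2-{[tert-butyl(dimethyl)silyl]oxymethyl}-5,5,8a-trimethyl-1,4,4a,5,6,7,8,8a-octahydronaphthalen-1-yl]-3-methylpent-2-en-1-yl 30-[(tert-butyldimethylsilyl)oxy]triacontanoate
Conditions: EDC·HCl, DMAP, CH2Cl2, rt to 35 °C
Reagents that add atoms: none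
Why: Steglich-type carbodiimide esterification of the only free hydroxyl (primary allylic C15–OH) with the protected acid.

Step 18
Reactants: 29 (2E)-5-[(1S,4aR,8aR)-2-{[tert-butyl(dimethyl)silyl]oxymethyl}-5,5,8a-trimethyl-1,4,4a,5,6,7,8,8a-octahydronaphthalen-1-yl]-3-methylpent-2-en-1-yl 30-[(tert-butyldimethylsilyl)oxy]triacontanoate
Product: 30 (2E)-5-[(1S,4aR,8aR)-2-(hydroxymethyl)-5,5,8a-trimethyl-1,4,4a,5,6,7,8,8a-octahydronaphthalen-1-yl]-3-methylpent-2-en-1-yl 30-hydroxytriacontanoate
Conditions: HF·pyridine, pyridine/THF, 0 °C to rt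
Reagents that add atoms: none
Why: buffered fluoride cleavage of both primary silyl ethers should leave the allylic ester, both alkenes and the three stereocentres untouched.

**Compound list**

1 | 5-(trimethylsilyl)pent-4-yn-1-ol | C[Si](C)(C)C#CCCCO | starting material
2 | 5-(trimethylsilyl)pent-4-ynal | C[Si](C)(C)C#CCCC=O | intermediate
3 | 1-propynyllithium | [Li]C#CC | starting material
4 | 3-bromo-1,1-dimethoxypropane | COC(OC)CCBr | starting material
5 | 6,6-dimethoxyhex-2-yne | CC#CCCC(OC)OC | intermediate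
6 | (E)-alkenylzirconocene chloride from 5, zirconium on the methyl-bearing carbon (not isolated) | C/C(=C\CCC(OC)OC)[Zr](Cl)(C1C=CC=C1)C1C=CC=C1 | intermediate
7 | (E)-alkenyl(methyl)zinc from 6 (not isolated) | C/C(=C\CCC(OC)OC)[Zn]C | intermediate
8 | (5R,6E)-10,10-dimethoxy-6-methyl-1-(trimethylsilyl)dec-6-en-1-yn-5-ol | C[Si](C)(C)C#CCC[C@@H](O)/C(C)=C/CCC(OC)OC | intermediate
9 | (5R,6E)-10,10-dimethoxy-6-methyl-1-(trimethylsilyl)dec-6-en-1-yn-5-yl 2-methylpropanoate | C[Si](C)(C)C#CCC[C@@H](OC(=O)C(C)C)/C(C)=C/CCC(OC)OC | intermediate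
10 | trimethylsilyl ketene acetal of 9 (not isolated) | C[Si](C)(C)C#CCC[C@@H](OC(O[Si](C)(C)C)=C(C)C)/C(C)=C/CCC(OC)OC | intermediate
11 | trimethylsilyl ester of 12 (not isolated) | COC(OC)CC[C@H](C(C)(C)C(=O)O[Si](C)(C)C)/C(C)=C/CCC#C[Si](C)(C)C | intermediate
12 | (3S,4E)-3-(3,3-dimethoxypropyl)-2,2,4-trimethyl-9-(trimethylsilyl)non-4-en-8-ynoic acid | COC(OC)CC[C@H](C(C)(C)C(O)=O)/C(C)=C/CCC#C[Si](C)(C)C | intermediate
13 | (5S,6E)-5-(3,3-dimethoxypropyl)-4,4,6-trimethyl-11-(trimethylsilyl)undeca-1,6-dien-10-yn-3-one (not isolated) | COC(OC)CC[C@H](C(C)(C)C(=O)C=C)/C(C)=C/CCC#C[Si](C)(C)C | intermediate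
14 | (4S,5E)-5-methyl-4-(2-methyl-3-oxopent-4-en-2-yl)-10-(trimethylsilyl)dec-5-en-9-ynal | O=CCC[C@H](C(C)(C)C(=O)C=C)/C(C)=C/CCC#C[Si](C)(C)C | intermediate
15 | 4-[(1S,3S,4R)-4-hydroxy-2-methylidene-3-[4-(trimethylsilyl)but-3-yn-1-yl]cyclohexyl]-4-methylpent-1-en-3-one (ring B; 5,9-cis, axial 8-OH) | C[Si](C)(C)C#CCC[C@@H]1[C@H](O)CC[C@H](C(C)(C)C(=O)C=C)C1=C | intermediate
16 | (4aR,5S,6R,8aS)-6-hydroxy-1,1,4a-trimethyl-5-[4-(trimethylsilyl)but-3-yn-1-yl]octahydronaphthalen-2(1H)-one (trans-decalin) | C[Si](C)(C)C#CCC[C@@H]1[C@H](O)CC[C@@H]2C(C)(C)C(=O)CC[C@@]12C | intermediate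
17 | C3 tosylhydrazone of 16 (not isolated) | C[Si](C)(C)C#CCC[C@@H]1[C@H](O)CC[C@@H]2C(C)(C)C(=NNS(=O)(=O)c3ccc(C)cc3)CC[C@@]12C | intermediate
18 | (1S,2R,4aR,8aR)-5,5,8a-trimethyl-1-[4-(trimethylsilyl)but-3-yn-1-yl]decahydronaphthalen-2-ol | C[Si](C)(C)C#CCC[C@@H]1[C@H](O)CC[C@@H]2C(C)(C)CCC[C@@]12C | intermediate
19 | (1S,4aR,8aR)-5,5,8a-trimethyl-1-[4-(trimethylsilyl)but-3-yn-1-yl]octahydronaphthalen-2(1H)-one | C[Si](C)(C)C#CCC[C@@H]1C(=O)CC[C@@H]2C(C)(C)CCC[C@@]12C | intermediate
20 | (1S,4aR,8aR)-5,5,8a-trimethyl-1-[4-(trimethylsilyl)but-3-yn-1-yl]-1,4,4a,5,6,7,8,8a-octahydronaphthalen-2-yl trifluoromethanesulfonate | C[Si](C)(C)C#CCC[C@@H]1C(OS(=O)(=O)C(F)(F)F)=CC[C@@H]2C(C)(C)CCC[C@@]12C | intermediate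
21 | [(1S,4aR,8aR)-5,5,8a-trimethyl-1-[4-(trimethylsilyl)but-3-yn-1-yl]-1,4,4a,5,6,7,8,8a-octahydronaphthalen-2-yl]methanol | C[Si](C)(C)C#CCC[C@@H]1C(CO)=CC[C@@H]2C(C)(C)CCC[C@@]12C | intermediate
22 | tert-butyldimethylsilyl ether of 21 | C[Si](C)(C)C#CCC[C@@H]1C(CO[Si](C)(C)C(C)(C)C)=CC[C@@H]2C(C)(C)CCC[C@@]12C | intermediate
23 | {[(1S,4aR,8aR)-1-(but-3-yn-1-yl)-5,5,8a-trimethyl-1,4,4a,5,6,7,8,8a-octahydronaphthalen-2-yl]methoxy}(tert-butyl)dimethylsilane | C#CCC[C@@H]1C(CO[Si](C)(C)C(C)(C)C)=CC[C@@H]2C(C)(C)CCC[C@@]12C | intermediate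
24 | (E)-alkenyldimethylalane from 23, aluminium on C14 and methyl on C13 (not isolated) | C/C(=C\[Al](C)C)CC[C@@H]1C(CO[Si](C)(C)C(C)(C)C)=CC[C@@H]2C(C)(C)CCC[C@@]12C | intermediate
25 | (2E)-5-[(1S,4aR,8aR)-2-{[tert-butyl(dimethyl)silyl]oxymethyl}-5,5,8a-trimethyl-1,4,4a,5,6,7,8,8a-octahydronaphthalen-1-yl]-3-methylpent-2-en-1-ol | C/C(=C\CO)CC[C@@H]1C(CO[Si](C)(C)C(C)(C)C)=CC[C@@H]2C(C)(C)CCC[C@@]12C | intermediate
26 | 30-hydroxytriacontanoic acid | OCCCCCCCCCCCCCCCCCCCCCCCCCCCCCC(O)=O | starting material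
27 | tert-butyldimethylsilyl 30-[(tert-butyldimethylsilyl)oxy]triacontanoate (not isolated) | CC(C)(C)[Si](C)(C)OCCCCCCCCCCCCCCCCCCCCCCCCCCCCCC(=O)O[Si](C)(C)C(C)(C)C | intermediate
28 | 30-[(tert-butyldimethylsilyl)oxy]triacontanoic acid | CC(C)(C)[Si](C)(C)OCCCCCCCCCCCCCCCCCCCCCCCCCCCCCC(O)=O | intermediate
29 | bis(tert-butyldimethylsilyl) ether of the target (C17–O and C30–O silylated) | C/C(=C\COC(=O)CCCCCCCCCCCCCCCCCCCCCCCCCCCCCO[Si](C)(C)C(C)(C)C)CC[C@@H]1C(CO[Si](C)(C)C(C)(C)C)=CC[C@@H]2C(C)(C)CCC[C@@]12C | intermediate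
30 | (2E)-5-[(1S,4aR,8aR)-2-(hydroxymethyl)-5,5,8a-trimethyl-1,4,4a,5,6,7,8,8a-octahydronaphthalen-1-yl]-3-methylpent-2-en-1-yl 30-hydroxytriacontanoate | C/C(=C\COC(=O)CCCCCCCCCCCCCCCCCCCCCCCCCCCCCO)CC[C@@H]1C(CO)=CC[C@@H]2C(C)(C)CCC[C@@]12C | target

**Step count and risks**

Total steps: 18. Longest linear sequence: 16 (steps 2 to 15, then 17 and 18).

Step 8 (most at risk). Hydrogen-atom transfer may go to the vinyl ketone (conjugate reduction), or the tertiary radical may be reduced before it cyclises; facial control at C10 may also be incomplete. The fallback sets out from 15 and comes back at 16. HCl in CH2Cl2 at −40 °C adds in the Markovnikov sense to C10=CH2 and reversibly to the enone, giving the 10-chloro β-chloroethyl ketone F1. Triethylamine eliminates only the β-chloride and restores the enone, giving the tertiary chloride F2. Slow addition of Bu3SnH with AIBN in toluene at 110 °C then abstracts chlorine, forms the same C10 radical without any metal hydride, and closes ring A by tin-hydride radical conjugate addition to 16.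

Step 7. Lewis-acid activation of the vinyl ketone may open competing cationic ring closures or polymerisation; the developing C10 cation may lose a ring proton instead of the C20 hydrogen; the C5/C9 relationship may come out trans. The fallback sets out from 12 and comes back at 15, so that no enone is present when the Lewis acid is used. Me3SiCHN2 in MeOH/toluene gives the methyl ester acetal F3. Aqueous HCl in THF hydrolyses the acetal to the aldehyde ester F4. Me2AlCl closes ring B on F4 to the hydroxy ester F5. MeNH(OMe)·HCl with iPrMgCl gives the Weinreb amide F6. CH2=CHMgBr (excess, THF, 0 °C, acidic quench) gives 15.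

Step 3. Unligated background addition promoted by the zirconium by-product may erode the enantioselectivity, and hydrozirconation may place zirconium partly on the wrong alkyne carbon. The fallback sets out from 5 (with 2) and comes back at 8; it separates C–C bond formation from asymmetric induction. Hydrozirconation of 5 with Cp2Zr(H)Cl and iodinolysis give the vinyl iodide F7, whose regioisomer can be removed. Iodine–lithium exchange (t-BuLi, Et2O, −78 °C) and addition to 2 give the racemic allylic alcohol F8. Dess–Martin oxidation gives the enone F9. Corey–Bakshi–Shibata reduction with the (S)-methyl oxazaborolidine and BH3·SMe2 should return 8 with the R carbinol.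

Further compounds

F1 | step 8 | 1-chloro-4-[2-chloro-4-hydroxy-2-methyl-3-(4-trimethylsilylbut-3-ynyl)cyclohexyl]-4-methylpentan-3-one (C5, C8, C9 as in 15; C10 unassigned) | C[Si](C)(C)C#CCC[C@@H]1[C@H](O)CC[C@H](C(C)(C)C(=O)CCCl)C1(C)Cl
F2 | step 8 | 4-[2-chloro-4-hydroxy-2-methyl-3-(4-trimethylsilylbut-3-ynyl)cyclohexyl]-4-methylpent-1-en-3-one (C5, C8, C9 as in 15; C10 unassigned) | C[Si](C)(C)C#CCC[C@@H]1[C@H](O)CC[C@H](C(C)(C)C(=O)C=C)C1(C)Cl
F3 | step 7 | methyl (3S,4E)-3-(3,3-dimethoxypropyl)-2,2,4-trimethyl-9-(trimethylsilyl)non-4-en-8-ynoate | COC(OC)CC[C@H](C(C)(C)C(=O)OC)/C(C)=C/CCC#C[Si](C)(C)C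
F4 | step 7 | methyl (3S,4E)-2,2,4-trimethyl-3-(3-oxopropyl)-9-(trimethylsilyl)non-4-en-8-ynoate | O=CCC[C@H](C(C)(C)C(=O)OC)/C(C)=C/CCC#C[Si](C)(C)C
F5 | step 7 | methyl 2-[(1S,3S,4R)-4-hydroxy-2-methylidene-3-[4-(trimethylsilyl)but-3-yn-1-yl]cyclohexyl]-2-methylpropanoate | C[Si](C)(C)C#CCC[C@@H]1[C@H](O)CC[C@H](C(C)(C)C(=O)OC)C1=C
F6 | step 7 | 2-[(1S,3S,4R)-4-hydroxy-2-methylidene-3-[4-(trimethylsilyl)but-3-yn-1-yl]cyclohexyl]-N-methoxy-N,2-dimethylpropanamide | C[Si](C)(C)C#CCC[C@@H]1[C@H](O)CC[C@H](C(C)(C)C(=O)N(C)OC)C1=C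
F7 | step 3 | (4E)-5-iodo-1,1-dimethoxyhex-4-ene | C/C(I)=C\CCC(OC)OC
F8 | step 3 | racemic (6E)-10,10-dimethoxy-6-methyl-1-(trimethylsilyl)dec-6-en-1-yn-5-ol | C[Si](C)(C)C#CCCC(O)/C(C)=C/CCC(OC)OC
F9 | step 3 | (6E)-10,10-dimethoxy-6-methyl-1-(trimethylsilyl)dec-6-en-1-yn-5-one | C[Si](C)(C)C#CCCC(=O)/C(C)=C/CCC(OC)OC
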